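I could not get the catalyst's steps out of the earlier runs: in each closed flask, starting material and reagent fell together. So I counted half-lives instead. You asked for a quick number, and this is how I got mine.

| setting | maple | cedar | ash | Thursday's | Friday's | Wednesday's | Monday's |
|---|---|---|---|---|---|---|---|
| starting material | 0.10 M | 0.10 M | 0.10 M | 0.10 M (fed, over 1.60 h) | 0.10 M | 0.10 M | 0.10 M |
| reagent | 0.11 M | 0.11 M | 0.11 M | 0.110 M | 0.110 M | 0.110 M (fed, over 1.60 h) | 0.110 M |
| free catalyst | 62 µM | 31 µM | 46 µM | 62 µM | 62 µM | 62 µM | 62 µM |
| remark | run made earlier | run made earlier | run made earlier | a stirred flask in which starting material is dosed at a steady rate over 1.60 h without added volume, worked up at 2.0 h | a closed flask charged with all of it at once and left for 2.0 h | a stirred flask in which reagent is dosed at a steady rate over 1.60 h without added volume, worked up at 2.0 h | a single well-mixed tank run continuously and read at steady state, 2.0 h in it on average |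
| time |  |  |  | 2.0 h | 2.0 h | 2.0 h |  |

| maple: time / min | maple: target / % | cedar: time / min | cedar: target / % | ash: time / min | ash: target / % |
|---|---|---|---|---|---|
| 12.0 | 9.7 | 6.00 | 2.6 | 6.00 | 3.8 |
| 25.0 | 18.4 | 20.0 | 8.0 | 20.0 | 11.2 |
| 40.0 | 27.0 | 30.0 | 11.4 | 30.0 | 16.9 |
| 50.0 | 32.9 | 50.0 | 18.3 | 50.0 | 25.2 |
| 60.0 | 37.5 | 80.0 | 26.3 | 80.0 | 36.6 |
| 80.0 | 45.0 | 90.0 | 28.7 | 90.0 | 39.2 |

(standard deviation of a reading: 0.3 percentage points)

- the stated concentrations are those of everything mixed, before any reaction; amounts are the same in each set-up
- the feed brings no volume worth counting
- the earlier runs were made in a closed, stirred flask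

- the set-up with the highest amount of target at the outlet or at the end, in percent of the starting material put in ("none" if the first two lie within 2 percentage points) (Thursday's / Friday's / Wednesday's / Monday's / none)
- amount of target at the outlet or at the end, in percent of the starting material put in, Thursday's
- amount of target at the outlet or at the end, in percent of the starting material put in, Friday's
- amount of target at the outlet or at the end, in percent of the starting material put in, Wednesday's
- amount of target at the outlet or at the end, in percent of the starting material put in, Monday's

Friday's flask holds the maple charge, so I used maple's last reading. With the charges nearly equal, I took target over what was left to grow in step with time. The 45.0 % at 80.0 min then gave 97.8 min. That is my reading of the second-order half-life of this charge, the time a closed flask takes to turn half of the starting material into target. Maple's first reading gave 112 min, so it drifted, and I kept the later figure.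

Friday's 2.0 h counted 1.23 half-lives, and the share converted is the count over one plus the count, so I said 55.1 %. In a dosed flask the average portion enters at 0.800 h and has 1.20 h left, less than Friday's time, which gave me 42.4 %.

The forecast gave 42.5 % for Thursday's, 56.5 % for Friday's, 43.5 % for Wednesday's and 44.5 % for Monday's, a little above me on Friday's: "The batch flask wins clearly."

The flasks gave 47.1 %, 57.6 %, 44.1 % and 43.7 % in that order, so Friday's came first.

    catalyst intermediate B ⇌ free catalyst + target (K = 0.110 M, k = 5500 h⁻¹)
    reagent + free catalyst → catalyst intermediate A (k = 15000 M⁻¹ h⁻¹)
    starting material + catalyst intermediate A → catalyst intermediate B (k = 24000 M⁻¹ h⁻¹)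
    starting material + target → side product (k = 1.10 M⁻¹ h⁻¹)

In Friday's flask, by 1.00 h, starting material had fallen to 59.6 % and target had risen to 37.1 %, against 38.0 % from the count, with 43.9 % of the catalyst free. By 2.00 h starting material stood at 34.3 %, while its passing with target into side product had made 8.06 %. For Monday's tank, target over the square of what is left equals the count, which gives 41.7 %. Monday's tank held 43.7 %.

All runs were computed for substances that don't exist; scatter was added.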